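(The readings were computed for an exercise, and the scatter is random.)

At 5.0 h, the reading of this flask bears on what the next run changes: more nucleophile, less protic impurity, or more time.

- red: electrophile 0.10 M; nucleophile 0.12 M; free base 0.15 M; protic impurity 0.050 M; run made earlier
- flask: electrophile 0.10 M; nucleophile 0.0800 M; free base 0.150 M; protic impurity 0.0500 M; time 5.0 h

red run (percent of the electrophile charged)

| time / min | electrophile / % | target / % |
|---|---|---|
| 4.00 | 85 | 10 |
| 12.0 | 70 | 18 |
| 20.0 | 63 | 27 |
| 30.0 | 50 | 34 |
| 50.0 | 40 | 38 |
| 60.0 | 34 | 42 |

(standard deviation of a reading: 2 percentage points)

- the reaction counts as stopped when no species that holds the electrophile changes by six tenths of a point or more over the second half of the time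

* which holds at 5.0 h: what has brought the reaction to rest, or that it has not come to rest (the free base has run out first / it is still moving / forward and back rates have come level / all of the electrophile has reacted / the nucleophile has run out first)
* part of the electrophile gone at 5.0 h
* the target standing at 5.0 h, as a percentage of the electrophile charged
* the isomer of the product standing at 5.0 h, as a percentage of the electrophile charged

The red run shows electrophile reaching target and also leaving by another road. If the other road runs on electrophile and protic impurity, which is an assumption made here, the ratio of those two rates contains neither time nor [electrophile] and follows [nucleophile]/[protic impurity]. In the red run it reads 2.13 up to 30.0 min, then 1.00 up to 60.0 min, a fall. On that assumption protic impurity was falling meanwhile, so between the middles of those stretches [nucleophile] reads as having dropped to 0.336 of its earlier value. That drop gives the nucleophile cost, the nucleophile spent per target made: 2.47. It is a rough reading, since the late stretch gained 8 percentage points of target against a scatter of 2 points.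

At that cost, this flask's 0.0800 M of nucleophile pays for about 32.4% of target and isomer together. If so, waiting buys little there, and the next run should get more nucleophile.

The forecast says it is still moving, with 76.5% gone, 50% target and 26.5% isomer, on the ground that “this looks like parallel formation”. Its target alone stands above the reckoning here, and that is where the two part.

In the flask, it is still moving, with 80.8% gone, 28.9% target and 10.7% isomer.

    target ⇌ isomer of the product (K = 0.743, k = 0.00170 /min)
    electrophile + nucleophile → acid set free + target (k = 0.198 /M/min)
    acid set free + free base ⇌ salt of the base, settled at all times (K = 8.20 /M)
    electrophile + protic impurity → quenched substrate (k = 0.167 /M/min)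
    nucleophile + acid set free ⇌ protonated nucleophile, settled at all times (K = 53100 /M)

The acid set free has two partners: parking on nucleophile, scaled by its charge, stands at 4200 against 1.2 on free base, and at 5.00 h the flask holds 0.0387 M of protonated nucleophile with 99.7% of the free base left. Counting target and isomer as target made, the nucleophile cost comes to 1.98 in this flask, and to 1.94 in the neighbour with 0.013 M of protic impurity, where 47% of the electrophile still stands.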